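**Plan**

Ring A is the benzene ring of the chroman and ring B is the quinone.
- Retrosynthesis: the two silicon groups (O‑TIPS on ring A, 2‑(trimethylsilyl)ethyl on the quinone oxygen) come off last. Ring B is then cut at three bonds: carbonyl C (the one next to the chromanyl‑bearing carbon)–C(prenyl), the same carbonyl C–C(chromanyl), and CH–C(second carbonyl). This gives a terminal alkyne, one CO and an alkoxy(alkenyl)carbene of chromium.
- The alkyne goes back through its aldehyde and acid to a 2H‑chromene made from 2,4,6‑trihydroxybenzaldehyde and acrolein.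
- Forward order: the pyran ring is closed first onto ring A, the ring A prenyl is placed by an aromatic Claisen shift from O‑5, and ring B is built last, all six carbons in one benzannulation, and oxidised to the quinone in the same flask.
- Enabling feature: ring B has its two carbonyl carbons para, a single ring CH beside the chromanyl‑bearing carbon, and an O/prenyl pair on the opposite edge. That is the pattern a terminal alkyne, CO and an α‑alkoxy‑β‑alkyl alkenylcarbene deliver regioselectively as a 4‑methoxyphenol.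
- Stereochemistry: the only stereocentre (C3 of the chroman, R) is set by Ru–BINAP hydrogenation of the chromene‑3‑carboxylic acid and carried through a non‑basic aldehyde‑to‑alkyne homologation; the annulation does not touch it.

Key step: step 17

Remark: the (R)‑BINAP antipode is assigned to the (3S)‑acid by analogy with the sense of hydrogenation of tiglic acid; should the sense be opposite, the (S)‑ligand is used.

**Route**

Step 1
Reactants: 1 2,4,6-trihydroxybenzaldehyde
Product: 2 2,6-dihydroxy-4-[(triisopropylsilyl)oxy]benzaldehyde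
Conditions: TIPSCl (1.05 equiv), imidazole, DMF, 0 °C
Reagents that add atoms: triisopropylsilyl chloride, CC(C)[Si](Cl)(C(C)C)C(C)C
Why: Silyl ether formation; the 4‑hydroxyl is the most acidic and the only one not flanked by or hydrogen‑bonded to the formyl group, so one equivalent of the bulky chlorosilane should silylate it selectively.

Step 2
Reactants: 2 2,6-dihydroxy-4-[(triisopropylsilyl)oxy]benzaldehyde; 3 acrolein
Product: 5 5-hydroxy-7-[(triisopropylsilyl)oxy]-2H-chromene-3-carbaldehyde, via aldol adduct 4 (not isolated)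
Conditions: K2CO3, 1,4-dioxane, 90 °C
Reagents that add atoms: none
Why: Oxa‑Michael addition of one of the two homotopic ortho‑phenoxides to acrolein followed by intramolecular aldol condensation onto the formyl group (chromene annulation) closes the pyran ring, and because the two ortho hydroxyls are equivalent only one chromene can form.

Step 3
Reactants: 6 2-methylbut-3-en-2-ol
Product: 8 tert-butyl 2-methylbut-3-en-2-yl carbonate, via lithium alkoxide 7 (not isolated)
Conditions: n-BuLi, THF, 0 °C; then Boc2O, 0 °C to rt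
Reagents that add atoms: di-tert-butyl dicarbonate, CC(C)(C)OC(=O)OC(=O)OC(C)(C)C
Why: O‑Acylation of a lithium alkoxide with Boc2O is the standard preparation of tertiary allylic tert‑butyl carbonates.

Step 4
Reactants: 5 5-hydroxy-7-[(triisopropylsilyl)oxy]-2H-chromene-3-carbaldehyde; 8 tert-butyl 2-methylbut-3-en-2-yl carbonate
Product: 9 5-[(2-methylbut-3-en-2-yl)oxy]-7-[(triisopropylsilyl)oxy]-2H-chromene-3-carbaldehyde
Conditions: Pd(PPh3)4 (3 mol %), THF, 4 Å MS, 0 °C to rt
Reagents that add atoms: none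
Why: Tsuji–Trost O‑allylation: zerovalent palladium ionises the carbonate to a 1,1‑dimethylallyl complex and tert‑butoxide, which deprotonates the phenol, and phenoxide attack at the more substituted allyl terminus gives the tertiary ether as the kinetic product.

Step 5
Reactants: 9 5-[(2-methylbut-3-en-2-yl)oxy]-7-[(triisopropylsilyl)oxy]-2H-chromene-3-carbaldehyde
Product: 11 5-hydroxy-6-(3-methylbut-2-en-1-yl)-7-[(triisopropylsilyl)oxy]-2H-chromene-3-carbaldehyde, via Claisen dienone 10 (not isolated)
Conditions: toluene, 110 °C, sealed tube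
Reagents that add atoms: none
Why: Aromatic Claisen rearrangement ([3,3] shift with allyl inversion) can only deliver the group to C6, the single unsubstituted position ortho to O‑5 (C4a is blocked), and enolisation of the dienone restores the arene with a linear prenyl group.

Step 6
Reactants: 11 5-hydroxy-6-(3-methylbut-2-en-1-yl)-7-[(triisopropylsilyl)oxy]-2H-chromene-3-carbaldehyde
Product: 12 5-methoxy-6-(3-methylbut-2-en-1-yl)-7-[(triisopropylsilyl)oxy]-2H-chromene-3-carbaldehyde
Conditions: MeI, K2CO3, acetone, 50 °C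
Reagents that add atoms: iodomethane, CI
Why: Williamson etherification of the only free phenol; the aryl triisopropylsilyl ether should tolerate carbonate in acetone.

Step 7
Reactants: 12 5-methoxy-6-(3-methylbut-2-en-1-yl)-7-[(triisopropylsilyl)oxy]-2H-chromene-3-carbaldehyde
Product: 13 5-methoxy-6-(3-methylbut-2-en-1-yl)-7-[(triisopropylsilyl)oxy]-2H-chromene-3-carboxylic acid
Conditions: NaClO2, NaH2PO4, 2-methylbut-2-ene (excess), t-BuOH/H2O, 0 °C to rt
Reagents that add atoms: sodium chlorite, [Na+].[O-]Cl=O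
Why: Pinnick oxidation converts the enal into the acid without touching alkenes, the hypochlorous acid by‑product being scavenged by the excess 2‑methylbut‑2‑ene.

Step 8
Reactants: 13 5-methoxy-6-(3-methylbut-2-en-1-yl)-7-[(triisopropylsilyl)oxy]-2H-chromene-3-carboxylic acid
Product: 14 (3S)-5-methoxy-6-(3-methylbut-2-en-1-yl)-7-[(triisopropylsilyl)oxy]chromane-3-carboxylic acid
Conditions: Ru(OAc)2[(R)-BINAP] (1 mol %), H2 (10 bar), MeOH, 25 °C
Reagents that add atoms: none
Why: Carboxylate‑directed asymmetric hydrogenation with a divalent ruthenium BINAP diacetate: the substrate binds as a chelating carboxylate, so hydrogen is delivered to one face of the C3=C4 bond and sets C3 as (S) in the acid (the arrangement that is 3R in the target), while the non‑coordinating prenyl alkene is not reduced.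

Step 9
Reactants: 14 (3S)-5-methoxy-6-(3-methylbut-2-en-1-yl)-7-[(triisopropylsilyl)oxy]chromane-3-carboxylic acid
Product: 15 [(3R)-5-methoxy-6-(3-methylbut-2-en-1-yl)-7-[(triisopropylsilyl)oxy]chroman-3-yl]methanol
Conditions: LiAlH4, THF, 0 °C; aqueous NaOH work-up
Reagents that add atoms: none
Why: Hydride reduction of the carboxylic acid to the primary alcohol with no change at C3 (the descriptor changes only through the priority rules).

Step 10
Reactants: 15 [(3R)-5-methoxy-6-(3-methylbut-2-en-1-yl)-7-[(triisopropylsilyl)oxy]chroman-3-yl]methanol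
Product: 16 (3S)-5-methoxy-6-(3-methylbut-2-en-1-yl)-7-[(triisopropylsilyl)oxy]chromane-3-carbaldehyde
Conditions: DMP, CH2Cl2, 0 °C to rt; used at once
Reagents that add atoms: none
Why: Dess–Martin oxidation is neutral and fast, so the enolisable α‑stereocentre of this β‑aryloxy aldehyde should not epimerise.

Step 11
Reactants: 16 (3S)-5-methoxy-6-(3-methylbut-2-en-1-yl)-7-[(triisopropylsilyl)oxy]chromane-3-carbaldehyde; 17 tetrabromomethane
Product: 18 (3R)-3-(2,2-dibromoethenyl)-5-methoxy-6-(3-methylbut-2-en-1-yl)-7-[(triisopropylsilyl)oxy]chromane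
Conditions: PPh3, Zn, CH2Cl2, rt (ylide preformed); then 16, 0 °C
Reagents that add atoms: none
Why: Corey–Fuchs dibromo‑olefination (a Wittig reaction) with the preformed, base‑free ylide avoids enolisation or retro‑oxa‑Michael opening of the aldehyde.

Step 12
Reactants: 18 (3R)-3-(2,2-dibromoethenyl)-5-methoxy-6-(3-methylbut-2-en-1-yl)-7-[(triisopropylsilyl)oxy]chromane
Product: 20 (3R)-3-ethynyl-5-methoxy-6-(3-methylbut-2-en-1-yl)-7-[(triisopropylsilyl)oxy]chromane, via lithium acetylide 19 (not isolated)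
Conditions: n-BuLi (2.2 equiv), THF, −78 °C; then H2O
Reagents that add atoms: none
Why: Bromine–lithium exchange and Fritsch–Buttenberg–Wiechell rearrangement (second stage of the Corey–Fuchs sequence) give the lithium acetylide, which is protonated on work‑up; the propargylic stereocentre is not acidic enough to be touched at −78 °C.

Step 13
Reactants: 21 2-(trimethylsilyl)ethanol; 22 trichloroethene
Product: 23 {2-[(E)-1,2-dichloroethenyloxy]ethyl}trimethylsilane
Conditions: KH, THF, −50 °C to rt
Reagents that add atoms: none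
Why: Base generates dichloroacetylene from trichloroethene in situ and the alkoxide adds to it, giving the 1,2‑dichlorovinyl ether that is the standard precursor of ynol ethers.

Step 14
Reactants: 23 {2-[(E)-1,2-dichloroethenyloxy]ethyl}trimethylsilane; 24 1-bromo-3-methylbut-2-ene
Product: 26 trimethyl{2-[(5-methylhex-4-en-1-yn-1-yl)oxy]ethyl}silane, via lithium alkynyl ether 25 (not isolated)
Conditions: n-BuLi (2.3 equiv), THF, −78 to −40 °C; then 24, HMPA, −78 °C to rt
Reagents that add atoms: none
Why: Dehydrochlorination and chlorine–lithium exchange give the lithium alkynyl ether, which is alkylated by the primary allylic bromide in an SN2 reaction.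

Step 15
Reactants: 26 trimethyl{2-[(5-methylhex-4-en-1-yn-1-yl)oxy]ethyl}silane
Product: 27 tributyl{(1E)-5-methyl-1-[2-(trimethylsilyl)ethoxy]hexa-1,4-dien-1-yl}stannane
Conditions: Bu3SnH, Pd(PPh3)4 (2 mol %), THF, 0 °C
Reagents that add atoms: tributyltin hydride, CCCC[SnH](CCCC)CCCC
Why: Palladium‑catalysed syn‑hydrostannation of a heteroatom‑substituted alkyne places tin on the oxygen‑bearing carbon and hydrogen cis to it, giving the (E)-α‑stannyl enol ether.

Step 16
Reactants: 27 tributyl{(1E)-5-methyl-1-[2-(trimethylsilyl)ethoxy]hexa-1,4-dien-1-yl}stannane; 28 hexacarbonylchromium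
Product: 31 pentacarbonyl{(2Z)-1-methoxy-6-methyl-2-[2-(trimethylsilyl)ethoxy]hepta-2,5-dien-1-ylidene}chromium, via alkenyllithium 29 (not isolated), via lithium acylchromate 30 (not isolated)
Conditions: n-BuLi, THF, −78 °C; Cr(CO)6, −78 to 0 °C; then Me3OBF4, CH2Cl2, 0 °C
Reagents that add atoms: trimethyloxonium tetrafluoroborate, C[O+](C)C.F[B-](F)(F)F
Why: Fischer carbene synthesis: tin–lithium exchange with retention gives the α‑alkoxyalkenyllithium without any deprotonation step, this adds to a CO ligand of Cr(CO)6, and the acylchromate is O‑methylated by the oxonium salt.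

Step 17
Reactants: 31 pentacarbonyl{(2Z)-1-methoxy-6-methyl-2-[2-(trimethylsilyl)ethoxy]hepta-2,5-dien-1-ylidene}chromium; 20 (3R)-3-ethynyl-5-methoxy-6-(3-methylbut-2-en-1-yl)-7-[(triisopropylsilyl)oxy]chromane
Product: 34 5-[(3R)-5-methoxy-6-(3-methylbut-2-en-1-yl)-7-[(triisopropylsilyl)oxy]chroman-3-yl]-3-(3-methylbut-2-en-1-yl)-2-[2-(trimethylsilyl)ethoxy]cyclohexa-2,5-diene-1,4-dione, via dienylketene complex 32 (not isolated), via methoxyphenol 33 (not isolated)
Conditions: THF (0.05 M), 50 °C; then (NH4)2Ce(NO3)6, MeCN/H2O, 0 °C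
Reagents that add atoms: water, O
Why: Loss of one CO from 31 lets the terminal alkyne 20 insert into the Cr=C bond, CO insertion then gives the chromium‑bound dienylketene 32, and its 6π‑electrocyclisation forms the bond between the ketene carbonyl carbon and the prenyl‑bearing alkene carbon, closing ring B as a cyclohexadienone that tautomerises to the chromium‑bound 4‑methoxyphenol 33. The closest known reaction type is the Dötz benzannulation of alkoxy(alkenyl)carbene chromium complexes with terminal alkynes, followed by the usual oxidative work‑up with tetravalent cerium, which strips the metal and turns the para‑methoxyphenol into the para‑quinone 34 (water supplies the new carbonyl oxygen and methanol leaves). Ring B is the only ring closed, by a thermal 6π‑electrocyclisation, its six carbons coming as a [3+2+1] set from three carbene‑ligand carbons, two alkyne carbons and one CO. No new stereocentre is formed; C3 of the chroman is a spectator propargylic centre, so the (R) configuration from step 8 is carried into the product. The step needs regioselective alkyne insertion, secured by the size difference between H and the secondary chromanyl group of a terminal alkyne (the substituted alkyne carbon ends next to the CO‑derived carbon); it also needs phenol formation rather than cyclopentannulation, favoured by an alkenyl methoxycarbene in THF, and a hydrogen pointing inward at the cyclising terminus, secured by the (Z) enol ether geometry from step 15. In the oxidation only ring B has the para O,O relationship needed for quinone formation, so the 1,3,5‑oxygenated ring A, both prenyl groups and both silicon groups should survive.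

Step 18
Reactants: 34 5-[(3R)-5-methoxy-6-(3-methylbut-2-en-1-yl)-7-[(triisopropylsilyl)oxy]chroman-3-yl]-3-(3-methylbut-2-en-1-yl)-2-[2-(trimethylsilyl)ethoxy]cyclohexa-2,5-diene-1,4-dione
Product: 35 2-hydroxy-5-[(3R)-7-hydroxy-5-methoxy-6-(3-methylbut-2-en-1-yl)chroman-3-yl]-3-(3-methylbut-2-en-1-yl)cyclohexa-2,5-diene-1,4-dione
Conditions: TBAF (3 equiv), THF, 0 °C; then 1 M HCl to pH 3
Reagents that add atoms: none
Why: Fluoride cleaves the aryl silyl ether and triggers β‑elimination of the 2‑(trimethylsilyl)ethyl group from the quinone oxygen, which is a vinylogous ester oxygen and hence a good leaving group (as in the cleavage of 2‑(trimethylsilyl)ethyl esters), giving the hydroxyquinone after mild acidification.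

**Compound list**

1 | 2,4,6-trihydroxybenzaldehyde | O=Cc1c(O)cc(O)cc1O | starting material
2 | 2,6-dihydroxy-4-[(triisopropylsilyl)oxy]benzaldehyde | O=Cc1c(O)cc(O[Si](C(C)C)(C(C)C)C(C)C)cc1O | intermediate
3 | acrolein (prop-2-enal) | C=CC=O | starting material
4 | 4,5-dihydroxy-7-[(triisopropylsilyl)oxy]chromane-3-carbaldehyde (aldol adduct, diastereomer mixture) | O=CC1COc2cc(O[Si](C(C)C)(C(C)C)C(C)C)cc(O)c2C1O | intermediate (not isolated)
5 | 5-hydroxy-7-[(triisopropylsilyl)oxy]-2H-chromene-3-carbaldehyde | O=CC1=Cc2c(O)cc(O[Si](C(C)C)(C(C)C)C(C)C)cc2OC1 | intermediate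
6 | 2-methylbut-3-en-2-ol | C=CC(C)(C)O | starting material
7 | lithium 2-methylbut-3-en-2-olate | [Li]OC(C)(C)C=C | intermediate (not isolated)
8 | tert-butyl 2-methylbut-3-en-2-yl carbonate | C=CC(C)(C)OC(=O)OC(C)(C)C | intermediate
9 | 5-[(2-methylbut-3-en-2-yl)oxy]-7-[(triisopropylsilyl)oxy]-2H-chromene-3-carbaldehyde | O=CC1=Cc2c(OC(C)(C)C=C)cc(O[Si](C(C)C)(C(C)C)C(C)C)cc2OC1 | intermediate
10 | 6-(3-methylbut-2-en-1-yl)-5-oxo-7-[(triisopropylsilyl)oxy]-5,6-dihydro-2H-chromene-3-carbaldehyde (Claisen dienone, racemic at C6) | O=CC1=CC2=C(OC1)C=C(O[Si](C(C)C)(C(C)C)C(C)C)C(CC=C(C)C)C2=O | intermediate (not isolated)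
11 | 5-hydroxy-6-(3-methylbut-2-en-1-yl)-7-[(triisopropylsilyl)oxy]-2H-chromene-3-carbaldehyde | O=CC1=Cc2c(O)c(CC=C(C)C)c(O[Si](C(C)C)(C(C)C)C(C)C)cc2OC1 | intermediate
12 | 5-methoxy-6-(3-methylbut-2-en-1-yl)-7-[(triisopropylsilyl)oxy]-2H-chromene-3-carbaldehyde | O=CC1=Cc2c(OC)c(CC=C(C)C)c(O[Si](C(C)C)(C(C)C)C(C)C)cc2OC1 | intermediate
13 | 5-methoxy-6-(3-methylbut-2-en-1-yl)-7-[(triisopropylsilyl)oxy]-2H-chromene-3-carboxylic acid | OC(=O)C1=Cc2c(OC)c(CC=C(C)C)c(O[Si](C(C)C)(C(C)C)C(C)C)cc2OC1 | intermediate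
14 | (3S)-5-methoxy-6-(3-methylbut-2-en-1-yl)-7-[(triisopropylsilyl)oxy]chromane-3-carboxylic acid | COc1c(CC=C(C)C)c(O[Si](C(C)C)(C(C)C)C(C)C)cc2c1C[C@H](C(=O)O)CO2 | intermediate
15 | [(3R)-5-methoxy-6-(3-methylbut-2-en-1-yl)-7-[(triisopropylsilyl)oxy]chroman-3-yl]methanol | COc1c(CC=C(C)C)c(O[Si](C(C)C)(C(C)C)C(C)C)cc2c1C[C@H](CO)CO2 | intermediate
16 | (3S)-5-methoxy-6-(3-methylbut-2-en-1-yl)-7-[(triisopropylsilyl)oxy]chromane-3-carbaldehyde | COc1c(CC=C(C)C)c(O[Si](C(C)C)(C(C)C)C(C)C)cc2c1C[C@H](C=O)CO2 | intermediate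
17 | tetrabromomethane | BrC(Br)(Br)Br | starting material
18 | (3R)-3-(2,2-dibromoethenyl)-5-methoxy-6-(3-methylbut-2-en-1-yl)-7-[(triisopropylsilyl)oxy]chromane | COc1c(CC=C(C)C)c(O[Si](C(C)C)(C(C)C)C(C)C)cc2c1C[C@H](C=C(Br)Br)CO2 | intermediate
19 | lithium acetylide of 20 | COc1c(CC=C(C)C)c(O[Si](C(C)C)(C(C)C)C(C)C)cc2c1C[C@H](C#C[Li])CO2 | intermediate (not isolated)
20 | (3R)-3-ethynyl-5-methoxy-6-(3-methylbut-2-en-1-yl)-7-[(triisopropylsilyl)oxy]chromane | COc1c(CC=C(C)C)c(O[Si](C(C)C)(C(C)C)C(C)C)cc2c1C[C@H](C#C)CO2 | intermediate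
21 | 2-(trimethylsilyl)ethanol | C[Si](C)(C)CCO | starting material
22 | trichloroethene | ClC=C(Cl)Cl | starting material
23 | {2-[(E)-1,2-dichloroethenyloxy]ethyl}trimethylsilane | C[Si](C)(C)CCO/C(Cl)=C\Cl | intermediate
24 | 1-bromo-3-methylbut-2-ene (prenyl bromide) | BrCC=C(C)C | starting material
25 | lithium [2-(trimethylsilyl)ethoxy]acetylide | C[Si](C)(C)CCOC#C[Li] | intermediate (not isolated)
26 | trimethyl{2-[(5-methylhex-4-en-1-yn-1-yl)oxy]ethyl}silane | C[Si](C)(C)CCOC#CCC=C(C)C | intermediate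
27 | tributyl{(1E)-5-methyl-1-[2-(trimethylsilyl)ethoxy]hexa-1,4-dien-1-yl}stannane | C[Si](C)(C)CCO/C([Sn](CCCC)(CCCC)CCCC)=C\CC=C(C)C | intermediate
28 | hexacarbonylchromium, Cr(CO)6 | [Cr].[C-]#[O+].[C-]#[O+].[C-]#[O+].[C-]#[O+].[C-]#[O+].[C-]#[O+] | starting material
29 | {(1Z)-5-methyl-1-[2-(trimethylsilyl)ethoxy]hexa-1,4-dien-1-yl}lithium | C[Si](C)(C)CCO/C([Li])=C\CC=C(C)C | intermediate (not isolated)
30 | lithium pentacarbonyl{(2Z)-6-methyl-1-oxido-2-[2-(trimethylsilyl)ethoxy]hepta-2,5-dien-1-ylidene}chromate | [Li+].[O-]C(=[Cr])/C(OCC[Si](C)(C)C)=C/CC=C(C)C.[C-]#[O+].[C-]#[O+].[C-]#[O+].[C-]#[O+].[C-]#[O+] | intermediate (not isolated)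
31 | pentacarbonyl{(2Z)-1-methoxy-6-methyl-2-[2-(trimethylsilyl)ethoxy]hepta-2,5-dien-1-ylidene}chromium | COC(=[Cr])/C(OCC[Si](C)(C)C)=C/CC=C(C)C.[C-]#[O+].[C-]#[O+].[C-]#[O+].[C-]#[O+].[C-]#[O+] | intermediate
32 | tricarbonylchromium-bound dienylketene from 31, 20 and CO (cyclisation-competent isomer) | COc1c(CC=C(C)C)c(O[Si](C(C)C)(C(C)C)C(C)C)cc2c1C[C@H](C(=C=O)/C=C(OC)\C(OCC[Si](C)(C)C)=C\CC=C(C)C)CO2.[Cr].[C-]#[O+].[C-]#[O+].[C-]#[O+] | intermediate (not isolated)
33 | 4-methoxy-2-[(3R)-5-methoxy-6-(3-methylbut-2-en-1-yl)-7-[(triisopropylsilyl)oxy]chroman-3-yl]-6-(3-methylbut-2-en-1-yl)-5-[2-(trimethylsilyl)ethoxy]phenol (formed as its Cr(CO)3 complex) | COc1c(CC=C(C)C)c(O[Si](C(C)C)(C(C)C)C(C)C)cc2c1C[C@H](c1cc(OC)c(OCC[Si](C)(C)C)c(CC=C(C)C)c1O)CO2 | intermediate (not isolated)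
34 | 5-[(3R)-5-methoxy-6-(3-methylbut-2-en-1-yl)-7-[(triisopropylsilyl)oxy]chroman-3-yl]-3-(3-methylbut-2-en-1-yl)-2-[2-(trimethylsilyl)ethoxy]cyclohexa-2,5-diene-1,4-dione | COc1c(CC=C(C)C)c(O[Si](C(C)C)(C(C)C)C(C)C)cc2c1C[C@H](C1=CC(=O)C(OCC[Si](C)(C)C)=C(CC=C(C)C)C1=O)CO2 | intermediate
35 | 2-hydroxy-5-[(3R)-7-hydroxy-5-methoxy-6-(3-methylbut-2-en-1-yl)chroman-3-yl]-3-(3-methylbut-2-en-1-yl)cyclohexa-2,5-diene-1,4-dione (CNP0148998.1) | COc1c(CC=C(C)C)c(O)cc2c1C[C@H](C1=CC(=O)C(O)=C(CC=C(C)C)C1=O)CO2 | target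

**Totals**

Total step count: 18. Longest linear sequence: 13 (steps 1, 2, 4–12, 17, 18).

**Steps most likely to fail**

Step 17. The unsaturated chromium intermediates may be captured by the pendant trisubstituted alkene of the carbene ligand, or electrocyclisation at the substituted terminus may be slow enough for cyclobutenone or furan formation to compete; over‑oxidation in the cerium work‑up is a lesser risk. The fallback sets out from 21 and 20 and comes back at 33. Alcohol 21 is vinylated by transetherification with ethyl vinyl ether (Hg(OAc)2 cat.) to [2-(ethenyloxy)ethyl]trimethylsilane F1. α‑Lithiation (t‑BuLi, THF, −78 to 0 °C), addition to Cr(CO)6 and O‑methylation with Me3OBF4 give pentacarbonyl{1-methoxy-2-[2-(trimethylsilyl)ethoxy]prop-2-en-1-ylidene}chromium F2, which has no pendant alkene and an unsubstituted cyclising terminus. Dötz benzannulation of F2 with 20 (THF, 50 °C, air work‑up) closes the same ring B bond and gives 4-methoxy-2-[(3R)-5-methoxy-6-(3-methylbut-2-en-1-yl)-7-[(triisopropylsilyl)oxy]chroman-3-yl]-5-[2-(trimethylsilyl)ethoxy]phenol F3. Pd(PPh3)4‑catalysed O‑allylation with 8 gives its 2-methylbut-3-en-2-yl ether F4. Aromatic Claisen rearrangement of F4 (toluene, 110 °C) can only go to the one free ortho position and gives 33, which is oxidised with (NH4)2Ce(NO3)6 as in the second stage of step 17 to 34.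

Step 18. Fluoride or the liberated phenoxide may act as a base on the alkylquinone (tautomerisation to a quinone methide with loss of the C3 configuration) or add to the free quinone position. The fallback sets out from 34 and comes back at 35. The quinone is first reduced with Na2S2O4 (EtOAc/H2O) to 2-[(3R)-5-methoxy-6-(3-methylbut-2-en-1-yl)-7-[(triisopropylsilyl)oxy]chroman-3-yl]-6-(3-methylbut-2-en-1-yl)-5-[2-(trimethylsilyl)ethoxy]benzene-1,4-diol F5. Both silicon groups are then removed at this non‑electrophilic oxidation level (CsF, degassed DMF, 80 °C) to give 5-[(3R)-7-hydroxy-5-methoxy-6-(3-methylbut-2-en-1-yl)chroman-3-yl]-3-(3-methylbut-2-en-1-yl)benzene-1,2,4-triol F6. Exposure of F6 to air (EtOAc, pH 7 buffer) oxidises it to 35.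

Step 8. Facial selectivity in the hydrogenation may be insufficient for a single enantiomer, or forcing pressure may begin to reduce the prenyl alkene. The fallback sets out from 13 and comes back at 14. Hydrogenation with Ru(OAc)2[rac-BINAP] under the same mild conditions gives racemic 5-methoxy-6-(3-methylbut-2-en-1-yl)-7-[(triisopropylsilyl)oxy]chromane-3-carboxylic acid F7. Classical resolution with 1-phenylethylamine and fractional crystallisation gives the 1-phenylethylammonium (3S)-carboxylate F8 (the amine antipode is chosen by which salt crystallises). Acidification with dilute citric acid returns 14.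

**Further compounds**

F1 | step 17 | [2-(ethenyloxy)ethyl]trimethylsilane | C=COCC[Si](C)(C)C
F2 | step 17 | pentacarbonyl{1-methoxy-2-[2-(trimethylsilyl)ethoxy]prop-2-en-1-ylidene}chromium | COC(=[Cr])C(=C)OCC[Si](C)(C)C.[C-]#[O+].[C-]#[O+].[C-]#[O+].[C-]#[O+].[C-]#[O+]
F3 | step 17 | 4-methoxy-2-[(3R)-5-methoxy-6-(3-methylbut-2-en-1-yl)-7-[(triisopropylsilyl)oxy]chroman-3-yl]-5-[2-(trimethylsilyl)ethoxy]phenol | COc1c(CC=C(C)C)c(O[Si](C(C)C)(C(C)C)C(C)C)cc2c1C[C@H](c1cc(OC)c(OCC[Si](C)(C)C)cc1O)CO2
F4 | step 17 | 2-methylbut-3-en-2-yl ether of F3 | COc1c(CC=C(C)C)c(O[Si](C(C)C)(C(C)C)C(C)C)cc2c1C[C@H](c1cc(OC)c(OCC[Si](C)(C)C)cc1OC(C)(C)C=C)CO2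
F5 | step 18 | 2-[(3R)-5-methoxy-6-(3-methylbut-2-en-1-yl)-7-[(triisopropylsilyl)oxy]chroman-3-yl]-6-(3-methylbut-2-en-1-yl)-5-[2-(trimethylsilyl)ethoxy]benzene-1,4-diol | COc1c(CC=C(C)C)c(O[Si](C(C)C)(C(C)C)C(C)C)cc2c1C[C@H](c1cc(O)c(OCC[Si](C)(C)C)c(CC=C(C)C)c1O)CO2
F6 | step 18 | 5-[(3R)-7-hydroxy-5-methoxy-6-(3-methylbut-2-en-1-yl)chroman-3-yl]-3-(3-methylbut-2-en-1-yl)benzene-1,2,4-triol | COc1c(CC=C(C)C)c(O)cc2c1C[C@H](c1cc(O)c(O)c(CC=C(C)C)c1O)CO2
F7 | step 8 | racemic 5-methoxy-6-(3-methylbut-2-en-1-yl)-7-[(triisopropylsilyl)oxy]chromane-3-carboxylic acid | COc1c(CC=C(C)C)c(O[Si](C(C)C)(C(C)C)C(C)C)cc2c1CC(C(=O)O)CO2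
F8 | step 8 | 1-phenylethylammonium (3S)-5-methoxy-6-(3-methylbut-2-en-1-yl)-7-[(triisopropylsilyl)oxy]chromane-3-carboxylate (one amine antipode, whose hand the structure does not show) | COc1c(CC=C(C)C)c(O[Si](C(C)C)(C(C)C)C(C)C)cc2c1C[C@H](C(=O)[O-])CO2.CC([NH3+])c1ccccc1
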